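**Plan**
- Retrosynthesis: cut the acetate and the two O-protecting groups, then the arene C6–CO2H bond (back to C6–H), then the C4–C11 bond, which gives a tetralin C4 carbinol carbamate and a C11 secondary boronic ester. The tetralin itself is cut at C4–C4a (Friedel–Crafts) and C2–C3 (Michael).
- Forward: (2-methoxyphenyl)acetic acid → auxiliary-controlled Michael addition (C1) → Friedel–Crafts closure of the carbocycle → transfer hydrogenation (C4–O) → carbamate 12. Separately, a homoprenyl boronate is homologated by one carbon to boronic ester 19 (C11). 12 and 19 are joined by lithiation–borylation, followed by protodeboronation, arene C–H borylation/carboxylation, deprotection and selective acetylation.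
- Enabling feature: C4 is the secondary benzylic carbon of the tetralin ring, bonded to arene carbon C4a. Its O-carbamate therefore gives a configurationally stable benzyllithium, and the tertiary benzylic C–B bond formed in the coupling can be replaced by H with retention. C11 travels as an sp3 C–B bond that migrates with retention.
- Stereochemistry: C1 comes from the (R)-oxazolidinone auxiliary. The C4 carbinol comes from (S,S)-Ru transfer hydrogenation and is relayed to C4–H by retention/inversion/retention, placing the side chain trans to C1–CH2O. C11 comes from (+)-sparteine and is transferred unchanged.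
- The carboxyl is added last at C6, the only arene C–H with no ortho substituent.

Key step: step 10

Remark: locants follow the serrulatane skeleton (C1 carries the CH2O carbon C20, C4 the side chain, C8 the phenol oxygen, C6 the carboxyl, C11 is the side-chain methine). Ethyl 2,4,6-triisopropylbenzoate and (+)-sparteine are taken as commercial.

**Route**

Step 1
Reactants: 1 (2-methoxyphenyl)acetic acid
Product: 3 (4R)-4-benzyl-3-[(2-methoxyphenyl)acetyl]-1,3-oxazolidin-2-one, via mixed pivalic anhydride 2 (not isolated)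
Conditions: PivCl, Et3N, THF, −20 °C; then (R)-4-benzyl-1,3-oxazolidin-2-one, LiCl, −20 °C → rt
Reagents that add atoms: (R)-4-benzyl-1,3-oxazolidin-2-one, O=C1N[C@H](Cc2ccccc2)CO1
Why: Acylation of the oxazolidinone through the mixed pivalic anhydride (LiCl-assisted) is the standard way to make N-arylacetyl Evans imides and creates no stereocentre.

Step 2
Reactants: 3 (4R)-4-benzyl-3-[(2-methoxyphenyl)acetyl]-1,3-oxazolidin-2-one; 4 tert-butyl acrylate
Product: 6 tert-butyl (4R)-5-[(4R)-4-benzyl-2-oxo-1,3-oxazolidin-3-yl]-4-(2-methoxyphenyl)-5-oxopentanoate, via chlorotitanium enolate 5 (not isolated)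
Conditions: TiCl3(OiPr), i-Pr2NEt, CH2Cl2, 0 °C; then 4, 0 °C; aq. NH4Cl
Reagents that add atoms: none
Why: Evans chlorotitanium-enolate Michael addition: the chelated (Z)-enolate 5 is attacked by the acrylate on the face away from the benzyl group of the (R)-auxiliary, which should set the (R) benzylic centre that becomes C1.

Step 3
Reactants: 6 tert-butyl (4R)-5-[(4R)-4-benzyl-2-oxo-1,3-oxazolidin-3-yl]-4-(2-methoxyphenyl)-5-oxopentanoate
Product: 8 (4R)-4-benzyl-3-{[(1R)-8-methoxy-4-oxo-1,2,3,4-tetrahydronaphthalen-1-yl]carbonyl}-1,3-oxazolidin-2-one, via acid chloride 7 (not isolated)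
Conditions: SOCl2, rt; evaporate; AlCl3, CH2Cl2, 0 °C
Reagents that add atoms: none
Why: SOCl2 converts tert-butyl esters directly into acid chlorides, and intramolecular Friedel–Crafts acylation can close only the six-membered ring at the free position ortho to the side chain of the anisole (the classical 5-methoxy-1-tetralone closure) without touching the imide-bearing stereocentre.

Step 4
Reactants: 8 (4R)-4-benzyl-3-{[(1R)-8-methoxy-4-oxo-1,2,3,4-tetrahydronaphthalen-1-yl]carbonyl}-1,3-oxazolidin-2-one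
Product: 9 (4R)-4-benzyl-3-{[(1R,4S)-4-hydroxy-8-methoxy-1,2,3,4-tetrahydronaphthalen-1-yl]carbonyl}-1,3-oxazolidin-2-one
Conditions: RuCl[(S,S)-TsDPEN](p-cymene) (cat.), HCO2H/Et3N 5:2, CH2Cl2, 30 °C
Reagents that add atoms: none
Why: Noyori asymmetric transfer hydrogenation of the aryl ketone is catalyst-controlled, and the (S,S)-catalyst should give the (S)-carbinol, which is cis to the C1 substituent; the imide is inert.

Step 5
Reactants: 9 (4R)-4-benzyl-3-{[(1R,4S)-4-hydroxy-8-methoxy-1,2,3,4-tetrahydronaphthalen-1-yl]carbonyl}-1,3-oxazolidin-2-one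
Product: 10 (1S,4R)-4-(hydroxymethyl)-5-methoxy-1,2,3,4-tetrahydronaphthalen-1-ol
Conditions: LiBH4, THF, H2O (1 equiv), 0 °C → rt
Reagents that add atoms: none
Why: LiBH4 cleaves the N-acyloxazolidinone reductively to the primary alcohol (C20) without epimerisation at C1 and releases the auxiliary for recovery.

Step 6
Reactants: 10 (1S,4R)-4-(hydroxymethyl)-5-methoxy-1,2,3,4-tetrahydronaphthalen-1-ol
Product: 11 (1S,4R)-4-{[tert-butyl(dimethyl)silyl]oxymethyl}-5-methoxy-1,2,3,4-tetrahydronaphthalen-1-ol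
Conditions: TBSCl (1.05 equiv), imidazole, CH2Cl2, 0 °C
Reagents that add atoms: tert-butyldimethylsilyl chloride, CC(C)(C)[Si](C)(C)Cl
Why: Silylation discriminates the unhindered primary hydroxyl from the secondary benzylic one.

Step 7
Reactants: 11 (1S,4R)-4-{[tert-butyl(dimethyl)silyl]oxymethyl}-5-methoxy-1,2,3,4-tetrahydronaphthalen-1-ol
Product: 12 (1S,4R)-4-{[tert-butyl(dimethyl)silyl]oxymethyl}-5-methoxy-1,2,3,4-tetrahydronaphthalen-1-yl N,N-diisopropylcarbamate
Conditions: i-Pr2NCOCl, Et3N, CH2Cl2, reflux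
Reagents that add atoms: N,N-diisopropylcarbamoyl chloride, CC(C)N(C(C)C)C(=O)Cl
Why: Carbamoylation of the secondary benzylic alcohol installs the N,N-diisopropylcarbamate that acidifies C4–H, directs its lithiation and later serves as the leaving group.

Step 8
Reactants: 13 5-bromo-2-methylpent-2-ene
Product: 15 4,4,5,5-tetramethyl-2-(4-methylpent-3-en-1-yl)-1,3,2-dioxaborolane, via homoprenylmagnesium bromide 14 (not isolated)
Conditions: Mg, THF, rt; then i-PrOBpin, −78 °C → rt
Reagents that add atoms: 2-isopropoxy-4,4,5,5-tetramethyl-1,3,2-dioxaborolane, CC(C)OB1OC(C)(C)C(C)(C)O1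
Why: Grignard formation and trapping with an alkoxy pinacolborane is the standard entry to primary alkyl pinacol boronic esters, and the trisubstituted alkene is inert.

Step 9
Reactants: 16 ethyl 2,4,6-triisopropylbenzoate; 15 4,4,5,5-tetramethyl-2-(4-methylpent-3-en-1-yl)-1,3,2-dioxaborolane
Product: 19 (S)-4,4,5,5-tetramethyl-2-(6-methylhept-5-en-2-yl)-1,3,2-dioxaborolane, via lithiated benzoate 17 (not isolated), via boronate complex 18 (not isolated)
Conditions: s-BuLi, (+)-sparteine, Et2O, −78 °C; then 15, −78 °C; then reflux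
Reagents that add atoms: none
Why: Lithiation–borylation homologation: s-BuLi/(+)-sparteine removes one enantiotopic α-hydrogen of the ethyl ester to give the configurationally stable (R)-carbenoid 17, which adds to boron with retention, and 1,2-migration of the homoprenyl group with inversion expels the benzoate and should give the (S)-boronic ester.

Step 10
Reactants: 12 (1S,4R)-4-{[tert-butyl(dimethyl)silyl]oxymethyl}-5-methoxy-1,2,3,4-tetrahydronaphthalen-1-yl N,N-diisopropylcarbamate; 19 (S)-4,4,5,5-tetramethyl-2-(6-methylhept-5-en-2-yl)-1,3,2-dioxaborolane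
Product: 22 tert-butyl{[(1R,4S)-8-methoxy-4-[(2S)-6-methylhept-5-en-2-yl]-4-(4,4,5,5-tetramethyl-1,3,2-dioxaborolan-2-yl)-1,2,3,4-tetrahydronaphthalen-1-yl]methoxy}dimethylsilane, via lithiated carbamate 20 (not isolated), via boronate complex 21 (not isolated)
Conditions: s-BuLi, Et2O, −78 °C; then 19, −78 °C; then MgBr2, MeOH, −78 °C → rt
Reagents that add atoms: none
Why: s-BuLi removes the benzylic C4–H next to the carbamate with retention to give the configurationally stable α-carbamoyloxy benzyllithium 20, which adds to the boron of 19 with retention to give boronate 21, and on warming with MgBr2/MeOH the C11–B bond migrates to C4 anti to the departing carbamate (inversion at C4, retention at C11) to form the C4–C11 bond of 22. The closest known reaction type is the lithiation–borylation of secondary benzylic carbamates with secondary alkyl pinacol boronic esters to give tertiary benzylic boronic esters. No ring is closed. C4 is controlled by the (S)-carbinol centre of 12: retention then inversion places boron on the face of the departed oxygen and C11 on the face of the former hydrogen, trans to the C1 substituent. C11 is controlled by the C–B configuration of 19, which is transferred unchanged. The step needs deprotonation only at C4, the one C–H that is both benzylic and carbamate-activated (no diamine is used, so the arene C–H ortho to OMe is left alone), and it needs the hindered boronate not to revert, which the low temperature and the MgBr2/MeOH quench-promoter should secure.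

Step 11
Reactants: 22 tert-butyl{[(1R,4S)-8-methoxy-4-[(2S)-6-methylhept-5-en-2-yl]-4-(4,4,5,5-tetramethyl-1,3,2-dioxaborolan-2-yl)-1,2,3,4-tetrahydronaphthalen-1-yl]methoxy}dimethylsilane
Product: 23 tert-butyl{[(1R,4S)-8-methoxy-4-[(2S)-6-methylhept-5-en-2-yl]-1,2,3,4-tetrahydronaphthalen-1-yl]methoxy}dimethylsilane
Conditions: CsF, H2O (1.1 equiv), 1,4-dioxane, 45 °C
Reagents that add atoms: none
Why: Fluoride-promoted protodeboronation of tertiary benzylic pinacol boronic esters proceeds with retention, so hydrogen takes the place of boron and the side chain stays trans to the C1 substituent.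

Step 12
Reactants: 23 tert-butyl{[(1R,4S)-8-methoxy-4-[(2S)-6-methylhept-5-en-2-yl]-1,2,3,4-tetrahydronaphthalen-1-yl]methoxy}dimethylsilane
Product: 24 tert-butyl{[(1R,4S)-8-methoxy-4-[(2S)-6-methylhept-5-en-2-yl]-6-(4,4,5,5-tetramethyl-1,3,2-dioxaborolan-2-yl)-1,2,3,4-tetrahydronaphthalen-1-yl]methoxy}dimethylsilane
Conditions: [Ir(OMe)(cod)]2 (cat.), dtbpy, B2pin2, THF, 60 °C
Reagents that add atoms: bis(pinacolato)diboron, CC1(C)OB(OC1(C)C)B1OC(C)(C)C(C)(C)O1
Why: Iridium-catalysed arene C–H borylation is governed by sterics, and C6 is the only ring C–H with no ortho substituent (C5 is next to C4a, C7 next to the methoxy-bearing C8), as in the 5-selective borylation of 1,2,3-trisubstituted benzenes.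

Step 13
Reactants: 24 tert-butyl{[(1R,4S)-8-methoxy-4-[(2S)-6-methylhept-5-en-2-yl]-6-(4,4,5,5-tetramethyl-1,3,2-dioxaborolan-2-yl)-1,2,3,4-tetrahydronaphthalen-1-yl]methoxy}dimethylsilane
Product: 25 (5R,8S)-5-{[tert-butyl(dimethyl)silyl]oxymethyl}-4-methoxy-8-[(2S)-6-methylhept-5-en-2-yl]-5,6,7,8-tetrahydronaphthalene-2-carboxylic acid
Conditions: (IPr)CuCl (cat.), KOtBu, CO2 (1 atm), THF, 70 °C; then cold dilute HCl
Reagents that add atoms: carbon dioxide, O=C=O
Why: Copper(I)–NHC-catalysed carboxylation of aryl boronic esters (transmetalation to aryl copper, CO2 insertion) gives the benzoic acid, and silyl ether, methyl ether and alkene are inert to it.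

Step 14
Reactants: 25 (5R,8S)-5-{[tert-butyl(dimethyl)silyl]oxymethyl}-4-methoxy-8-[(2S)-6-methylhept-5-en-2-yl]-5,6,7,8-tetrahydronaphthalene-2-carboxylic acid
Product: 27 (5R,8S)-4-hydroxy-5-(hydroxymethyl)-8-[(2S)-6-methylhept-5-en-2-yl]-5,6,7,8-tetrahydronaphthalene-2-carboxylic acid, via phenol silyl ether 26 (not isolated)
Conditions: NaSEt, DMF, 130 °C; then 2 M HCl, THF, rt
Reagents that add atoms: none
Why: Thiolate SN2 demethylation of the aryl methyl ether tolerates the alkene and the carboxylate, and the acidic work-up hydrolyses the primary silyl ether.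

Step 15
Reactants: 27 (5R,8S)-4-hydroxy-5-(hydroxymethyl)-8-[(2S)-6-methylhept-5-en-2-yl]-5,6,7,8-tetrahydronaphthalene-2-carboxylic acid
Product: 28 (5R,8S)-5-(acetoxymethyl)-4-hydroxy-8-[(2S)-6-methylhept-5-en-2-yl]-5,6,7,8-tetrahydronaphthalene-2-carboxylic acid
Conditions: Novozym 435 (immobilised lipase B of Candida antarctica), vinyl acetate, MTBE, 35 °C
Reagents that add atoms: vinyl acetate, C=COC(C)=O
Why: Lipase-catalysed transesterification with vinyl acetate acylates primary aliphatic alcohols while phenols and aromatic acids are not acylated, as in the selective acetylation of hydroxyphenyl alkanols.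

**Compound list**

1 | (2-methoxyphenyl)acetic acid | COc1ccccc1CC(=O)O | starting material
2 | (2-methoxyphenyl)acetic pivalic anhydride | COc1ccccc1CC(=O)OC(=O)C(C)(C)C | intermediate
3 | (4R)-4-benzyl-3-[(2-methoxyphenyl)acetyl]-1,3-oxazolidin-2-one | COc1ccccc1CC(=O)N1[C@H](Cc2ccccc2)COC1=O | intermediate
4 | tert-butyl acrylate | C=CC(=O)OC(C)(C)C | starting material
5 | (Z)-dichloro(isopropoxy)titanium enolate of 3 | COc1ccccc1/C=C(\O[Ti](Cl)(Cl)OC(C)C)N1[C@H](Cc2ccccc2)COC1=O | intermediate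
6 | tert-butyl (4R)-5-[(4R)-4-benzyl-2-oxo-1,3-oxazolidin-3-yl]-4-(2-methoxyphenyl)-5-oxopentanoate | O=C([C@@H](c1ccccc1OC)CCC(=O)OC(C)(C)C)N1[C@H](Cc2ccccc2)COC1=O | intermediate
7 | (4R)-5-[(4R)-4-benzyl-2-oxo-1,3-oxazolidin-3-yl]-4-(2-methoxyphenyl)-5-oxopentanoyl chloride | O=C([C@@H](c1ccccc1OC)CCC(=O)Cl)N1[C@H](Cc2ccccc2)COC1=O | intermediate
8 | (4R)-4-benzyl-3-{[(1R)-8-methoxy-4-oxo-1,2,3,4-tetrahydronaphthalen-1-yl]carbonyl}-1,3-oxazolidin-2-one | O=C([C@@H]1CCC(=O)c2cccc(OC)c21)N1[C@H](Cc2ccccc2)COC1=O | intermediate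
9 | (4R)-4-benzyl-3-{[(1R,4S)-4-hydroxy-8-methoxy-1,2,3,4-tetrahydronaphthalen-1-yl]carbonyl}-1,3-oxazolidin-2-one (cis) | O=C([C@@H]1CC[C@H](O)c2cccc(OC)c21)N1[C@H](Cc2ccccc2)COC1=O | intermediate
10 | (1S,4R)-4-(hydroxymethyl)-5-methoxy-1,2,3,4-tetrahydronaphthalen-1-ol (cis) | OC[C@@H]1CC[C@H](O)c2cccc(OC)c21 | intermediate
11 | (1S,4R)-4-{[tert-butyl(dimethyl)silyl]oxymethyl}-5-methoxy-1,2,3,4-tetrahydronaphthalen-1-ol | CC(C)(C)[Si](C)(C)OC[C@@H]1CC[C@H](O)c2cccc(OC)c21 | intermediate
12 | (1S,4R)-4-{[tert-butyl(dimethyl)silyl]oxymethyl}-5-methoxy-1,2,3,4-tetrahydronaphthalen-1-yl N,N-diisopropylcarbamate | CC(C)(C)[Si](C)(C)OC[C@@H]1CC[C@H](OC(=O)N(C(C)C)C(C)C)c2cccc(OC)c21 | intermediate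
13 | 5-bromo-2-methylpent-2-ene | CC(C)=CCCBr | starting material
14 | (4-methylpent-3-en-1-yl)magnesium bromide | CC(C)=CCC[Mg]Br | intermediate
15 | 4,4,5,5-tetramethyl-2-(4-methylpent-3-en-1-yl)-1,3,2-dioxaborolane | CC(C)=CCCB1OC(C)(C)C(C)(C)O1 | intermediate
16 | ethyl 2,4,6-triisopropylbenzoate | CCOC(=O)c1c(C(C)C)cc(C(C)C)cc1C(C)C | starting material
17 | (R)-1-lithioethyl 2,4,6-triisopropylbenzoate (sparteine complex) | C[C@@H]([Li])OC(=O)c1c(C(C)C)cc(C(C)C)cc1C(C)C | intermediate
18 | lithium boronate from 17 and 15 | C[C@@H]([B-]1(CCC=C(C)C)OC(C)(C)C(C)(C)O1)OC(=O)c1c(C(C)C)cc(C(C)C)cc1C(C)C.[Li+] | intermediate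
19 | (S)-4,4,5,5-tetramethyl-2-(6-methylhept-5-en-2-yl)-1,3,2-dioxaborolane | C[C@H](B1OC(C)(C)C(C)(C)O1)CCC=C(C)C | intermediate
20 | carbamate 12 lithiated at the carbamate carbon (Li in place of H, configuration retained) | CC(C)(C)[Si](C)(C)OC[C@@H]1CC[C@]([Li])(OC(=O)N(C(C)C)C(C)C)c2cccc(OC)c21 | intermediate
21 | lithium boronate from 20 and 19 | CC(C)(C)[Si](C)(C)OC[C@@H]1CC[C@]([B-]2(OC(C)(C)C(C)(C)O2)[C@@H](C)CCC=C(C)C)(OC(=O)N(C(C)C)C(C)C)c2cccc(OC)c21.[Li+] | intermediate
22 | tert-butyl{[(1R,4S)-8-methoxy-4-[(2S)-6-methylhept-5-en-2-yl]-4-(4,4,5,5-tetramethyl-1,3,2-dioxaborolan-2-yl)-1,2,3,4-tetrahydronaphthalen-1-yl]methoxy}dimethylsilane | CC(C)(C)[Si](C)(C)OC[C@@H]1CC[C@@](B2OC(C)(C)C(C)(C)O2)([C@@H](C)CCC=C(C)C)c2cccc(OC)c21 | intermediate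
23 | tert-butyl{[(1R,4S)-8-methoxy-4-[(2S)-6-methylhept-5-en-2-yl]-1,2,3,4-tetrahydronaphthalen-1-yl]methoxy}dimethylsilane | CC(C)(C)[Si](C)(C)OC[C@@H]1CC[C@@H]([C@@H](C)CCC=C(C)C)c2cccc(OC)c21 | intermediate
24 | tert-butyl{[(1R,4S)-8-methoxy-4-[(2S)-6-methylhept-5-en-2-yl]-6-(4,4,5,5-tetramethyl-1,3,2-dioxaborolan-2-yl)-1,2,3,4-tetrahydronaphthalen-1-yl]methoxy}dimethylsilane | CC(C)(C)[Si](C)(C)OC[C@@H]1CC[C@@H]([C@@H](C)CCC=C(C)C)c2cc(B3OC(C)(C)C(C)(C)O3)cc(OC)c21 | intermediate
25 | (5R,8S)-5-{[tert-butyl(dimethyl)silyl]oxymethyl}-4-methoxy-8-[(2S)-6-methylhept-5-en-2-yl]-5,6,7,8-tetrahydronaphthalene-2-carboxylic acid | CC(C)(C)[Si](C)(C)OC[C@@H]1CC[C@@H]([C@@H](C)CCC=C(C)C)c2cc(C(=O)O)cc(OC)c21 | intermediate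
26 | (5R,8S)-5-{[tert-butyl(dimethyl)silyl]oxymethyl}-4-hydroxy-8-[(2S)-6-methylhept-5-en-2-yl]-5,6,7,8-tetrahydronaphthalene-2-carboxylic acid | CC(C)(C)[Si](C)(C)OC[C@@H]1CC[C@@H]([C@@H](C)CCC=C(C)C)c2cc(C(=O)O)cc(O)c21 | intermediate
27 | (5R,8S)-4-hydroxy-5-(hydroxymethyl)-8-[(2S)-6-methylhept-5-en-2-yl]-5,6,7,8-tetrahydronaphthalene-2-carboxylic acid | OC[C@@H]1CC[C@@H]([C@@H](C)CCC=C(C)C)c2cc(C(=O)O)cc(O)c21 | intermediate
28 | (5R,8S)-5-(acetoxymethyl)-4-hydroxy-8-[(2S)-6-methylhept-5-en-2-yl]-5,6,7,8-tetrahydronaphthalene-2-carboxylic acid | CC(=O)OC[C@@H]1CC[C@@H]([C@@H](C)CCC=C(C)C)c2cc(C(=O)O)cc(O)c21 | target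

**Step count and risks**

Total steps: 15. Longest linear sequence: 13 (steps 1–7 and 10–15).

Steps most likely to fail:

1. Step 10. Boronate formation from two hindered partners may be slow or reversible, so that the lithiated carbamate racemises or decomposes before the 1,2-shift. Fallback, from 11 back to 23: the C4–C11 bond is made by a one-carbon homologation instead of a fragment union. Alcohol 11 is dehydrated with the Burgess reagent to tert-butyl{[(1R)-8-methoxy-1,2-dihydronaphthalen-1-yl]methoxy}dimethylsilane F1. Copper hydride-catalysed asymmetric hydroboration (CuCl, NaOtBu, the DTBM-SEGPHOS enantiomer that adds anti to the C1 substituent, HBpin) gives the trans benzylic pinacol boronic ester F2. Homologation of F2 with the (S)-α-lithioethyl benzoate made from 16 with s-BuLi/(−)-sparteine (C4 migrates with retention) gives the 1-borylethyl compound F3. Zweifel olefination (vinyllithium, then I2, NaOMe) gives the but-3-en-2-yl compound F4. 9-BBN hydroboration and B-alkyl Suzuki coupling with 1-bromo-2-methylprop-1-ene (Pd(dppf)Cl2, aq. K3PO4) complete the side chain and give 23.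

2. Step 11. Fluoride may fail to activate the very hindered tertiary boronate, or protonation may lose part of the C4 configuration. Fallback, from 22 back to 23: oxidation (H2O2, NaOH, THF, 0 °C; retention) gives the tertiary benzylic alcohol F5. Burgess dehydration (syn elimination towards the ring CH2) gives the 4-substituted 1,2-dihydronaphthalene F6. Li in NH3/THF at −78 °C reduces only the styrene double bond and should give the more stable trans-1,4 isomer 23, in which both benzylic substituents are pseudoaxial.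

3. Step 12. Hydroboration or isomerisation of the trisubstituted alkene by Ir–H/HBpin may compete with arene borylation. Fallback, from 23 back to 24: the alkene is masked (mCPBA, NaHCO3, CH2Cl2, 0 °C) as the side-chain epoxide F7, which is borylated as in step 12 to the epoxy aryl boronate F8. Deoxygenation (NaI, Zn, NaOAc, AcOH) restores the isopropylidene group, which has no geometry to lose, and gives 24.

Further compounds
F1 | step 10 | tert-butyl{[(1R)-8-methoxy-1,2-dihydronaphthalen-1-yl]methoxy}dimethylsilane | CC(C)(C)[Si](C)(C)OC[C@@H]1CC=Cc2cccc(OC)c21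
F2 | step 10 | tert-butyl{[(1R,4R)-8-methoxy-4-(4,4,5,5-tetramethyl-1,3,2-dioxaborolan-2-yl)-1,2,3,4-tetrahydronaphthalen-1-yl]methoxy}dimethylsilane | CC(C)(C)[Si](C)(C)OC[C@@H]1CC[C@@H](B2OC(C)(C)C(C)(C)O2)c2cccc(OC)c21
F3 | step 10 | tert-butyl{[(1R,4S)-8-methoxy-4-[(1R)-1-(4,4,5,5-tetramethyl-1,3,2-dioxaborolan-2-yl)ethyl]-1,2,3,4-tetrahydronaphthalen-1-yl]methoxy}dimethylsilane | CC(C)(C)[Si](C)(C)OC[C@@H]1CC[C@@H]([C@@H](C)B2OC(C)(C)C(C)(C)O2)c2cccc(OC)c21
F4 | step 10 | tert-butyl{[(1R,4S)-4-[(2S)-but-3-en-2-yl]-8-methoxy-1,2,3,4-tetrahydronaphthalen-1-yl]methoxy}dimethylsilane | CC(C)(C)[Si](C)(C)OC[C@@H]1CC[C@@H]([C@@H](C)C=C)c2cccc(OC)c21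
F5 | step 11 | (1R,4R)-4-{[tert-butyl(dimethyl)silyl]oxymethyl}-5-methoxy-1-[(2S)-6-methylhept-5-en-2-yl]-1,2,3,4-tetrahydronaphthalen-1-ol | CC(C)(C)[Si](C)(C)OC[C@@H]1CC[C@@](O)([C@@H](C)CCC=C(C)C)c2cccc(OC)c21
F6 | step 11 | tert-butyl{[(1R)-8-methoxy-4-[(2S)-6-methylhept-5-en-2-yl]-1,2-dihydronaphthalen-1-yl]methoxy}dimethylsilane | CC(C)(C)[Si](C)(C)OC[C@@H]1CC=C([C@@H](C)CCC=C(C)C)c2cccc(OC)c21
F7 | step 12 | tert-butyl{[(1R,4S)-4-[(2S)-4-(3,3-dimethyloxiran-2-yl)butan-2-yl]-8-methoxy-1,2,3,4-tetrahydronaphthalen-1-yl]methoxy}dimethylsilane | CC(C)(C)[Si](C)(C)OC[C@@H]1CC[C@@H]([C@@H](C)CCC2OC2(C)C)c2cccc(OC)c21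
F8 | step 12 | tert-butyl{[(1R,4S)-4-[(2S)-4-(3,3-dimethyloxiran-2-yl)butan-2-yl]-8-methoxy-6-(4,4,5,5-tetramethyl-1,3,2-dioxaborolan-2-yl)-1,2,3,4-tetrahydronaphthalen-1-yl]methoxy}dimethylsilane | CC(C)(C)[Si](C)(C)OC[C@@H]1CC[C@@H]([C@@H](C)CCC2OC2(C)C)c2cc(B3OC(C)(C)C(C)(C)O3)cc(OC)c21
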